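## Retrosynthetic overview

1. The target comes from a fully silylated α-(aryl-silyloxymethyl)-β-benzyl-γ-butyrolactone by C=O → CH2 deoxygenation and global desilylation. The tetrahydrofuran is the lactone ring carried through.
2. C7–C8 is made by a syn-selective, 3,4-trans aldol addition of the potassium enolate of an (R)-β-(arylmethyl)-γ-butyrolactone to O-TBS-syringaldehyde. This sets C7 and C8 from C8'.
3. The lactone comes from a catalytic enantioselective carbonylative ring expansion (four- to five-membered) of a prochiral 3-(arylmethyl)oxetane with CO. This is the key step and sets C8'.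
4. The aryl–C7' bond comes from hydroboration/B-alkyl Suzuki coupling of 3-methyleneoxetane with O-TIPS-4-bromoguaiacol (made from catechol). Syringaldehyde comes from p-cresol by exhaustive bromination/hydrolysis and copper-catalysed methoxylation.
5. Ring order: both arenes and the oxetane are bought. The only ring-forming event is oxetane → γ-lactone, and that ring ends as the tetrahydrofuran.

Numbering used: C7 is the carbinol carbon and C8 the ring carbon bearing it. C8' is the ring carbon bearing the benzyl group and C7' is the benzyl CH2. C9 and C9' are the two OCH2 carbons. The target is (7S,8R,8'R), with the ring substituents trans and C7/C8 syn.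

Assumption: 3-methyleneoxetane is taken as commercially available. The sense of induction of the new catalyst in step 4 cannot be known beforehand, so the (R,R)-ligand is written and its mirror image is used if the opposite lactone enantiomer results.

## Route

Step 1
Reactants: 1 catechol
Product: 2 guaiacol (2-methoxyphenol)
Conditions: MeI (1.0 equiv), K2CO3 (1.0 equiv), acetone, reflux (slight excess of 1; 1 removed by aqueous wash, veratrole by distillation)
Reagents that add atoms: iodomethane (MeI), CI
Why: Williamson ether synthesis with one equivalent of electrophile gives mainly the mono-ether, because the remaining hydrogen-bonded OH of 2 is less acidic than the first OH of 1.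

Step 2
Reactants: 2 guaiacol
Product: 4 (4-bromo-2-methoxyphenoxy)triisopropylsilane, via 4-bromo-2-methoxyphenol 3 (not isolated)
Conditions: NBS (1.0 equiv), DMF, 0 °C, 1 h; then imidazole (2.5 equiv), TIPSCl (1.2 equiv), rt
Reagents that add atoms: N-bromosuccinimide, O=C1CCC(=O)N1Br; chlorotriisopropylsilane (TIPSCl), CC(C)[Si](Cl)(C(C)C)C(C)C
Why: Electrophilic aromatic bromination goes para to the free OH, the strongest director, and the phenol is then capped in the same flask by imidazole-promoted silyl ether formation.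

Step 3
Reactants: 5 3-methyleneoxetane; 4 (4-bromo-2-methoxyphenoxy)triisopropylsilane
Product: 7 3-[3-methoxy-4-(triisopropylsilyloxy)benzyl]oxetane, via B-(oxetan-3-ylmethyl)-9-BBN 6 (not isolated)
Conditions: 5, 9-BBN-H (1.1 equiv), THF, rt; then 4, PdCl2(dppf) (3 mol %), K3PO4 (3 M aq), DMF, 50 °C
Reagents that add atoms: none
Why: Anti-Markovnikov hydroboration of the 1,1-disubstituted alkene followed by B-alkyl Suzuki–Miyaura coupling forms the aryl–C7' bond without radicals or Lewis acids, so the oxetane and the TIPS ether survive.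

Step 4
Reactants: 7 3-[3-methoxy-4-(triisopropylsilyloxy)benzyl]oxetane; 8 carbon monoxide
Product: 9 (4R)-4-[3-methoxy-4-(triisopropylsilyloxy)benzyl]oxolan-2-one
Conditions: [(R,R)-(salen)Cr(THF)2][Co(CO)4] (5 mol %; salen = N,N'-bis(3,5-di-tert-butylsalicylidene)cyclohexane-1,2-diaminato; preformed from (R,R)-(salen)CrCl and NaCo(CO)4), CO (60 bar), DME, 60 °C, 48 h
Reagents that add atoms: none
Why: Proposed new method: the chiral trivalent-chromium salen cation binds the oxetane oxygen and makes the two enantiotopic O–CH2 carbons diastereotopic, the ion-paired [Co(CO)4]− opens only one of them by SN2 attack, migratory CO insertion gives an acylcobalt, and the chromium alkoxide closes onto it to release the γ-lactone and the catalyst, so that C8' (never touched itself) becomes R purely through the choice of which C–O bond is broken; the closest known reaction types are the non-asymmetric Lewis acid/[Co(CO)4]− carbonylative ring expansion of epoxides and oxetanes, the enantioselective carbonylation of meso-epoxides to β-lactones and the (salen)metal-catalysed desymmetrising opening of 3-substituted oxetanes, whereas an enantioselective oxetane-to-butyrolactone carbonylative expansion is not known.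

Step 5
Reactants: 10 p-cresol
Product: 13 3,5-dibromo-4-hydroxybenzaldehyde, via 2,6-dibromo-4-methylphenol 11 (not isolated), via 2,6-dibromo-4-(dibromomethyl)phenol 12 (not isolated)
Conditions: Br2 (2.05 equiv), o-dichlorobenzene, 35 °C; Br2 (2.05 equiv), 155 °C; then H2O, 100 °C
Reagents that add atoms: bromine, BrBr; water, O
Why: Fast electrophilic ring bromination at both positions ortho to OH is followed at high temperature by double side-chain bromination of the methyl group, and hydrolysis of the resulting gem-dibromide gives the aldehyde.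

Step 6
Reactants: 13 3,5-dibromo-4-hydroxybenzaldehyde
Product: 14 syringaldehyde (4-hydroxy-3,5-dimethoxybenzaldehyde)
Conditions: NaOMe (4 equiv), CuCl (10 mol %), DMF–MeOH, 115 °C; then aq HCl
Reagents that add atoms: sodium methoxide, C[O-].[Na+]
Why: Copper-catalysed Ullmann-type methoxylation replaces both aryl bromides, which are activated by the para formyl group, and the phenoxide present needs no protection.

Step 7
Reactants: 14 syringaldehyde
Product: 15 4-(tert-butyldimethylsilyloxy)-3,5-dimethoxybenzaldehyde
Conditions: TBSCl (1.3 equiv), imidazole (2.5 equiv), DMF, rt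
Reagents that add atoms: tert-butylchlorodimethylsilane (TBSCl), CC(C)(C)[Si](C)(C)Cl
Why: Imidazole-promoted silyl ether formation masks the acidic phenol, which would otherwise quench the enolate and deactivate the aldehyde in step 8.

Step 8
Reactants: 9 (4R)-4-[3-methoxy-4-(triisopropylsilyloxy)benzyl]oxolan-2-one; 15 4-(tert-butyldimethylsilyloxy)-3,5-dimethoxybenzaldehyde
Product: 18 (3S,4R)-3-{(S)-[4-(tert-butyldimethylsilyloxy)-3,5-dimethoxyphenyl](triethylsilyloxy)methyl}-4-[3-methoxy-4-(triisopropylsilyloxy)benzyl]oxolan-2-one, via potassium lactone enolate 16 (not isolated), via potassium aldolate 17 (not isolated)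
Conditions: KN(SiMe3)2 (KHMDS, 1.1 equiv), THF, −78 °C; 15, −78 °C, 1 h; TESCl (1.5 equiv), −78 to −40 °C; pH 7 buffer
Reagents that add atoms: chlorotriethylsilane (TESCl), CC[Si](Cl)(CC)CC
Why: In this aldol addition the enolate is attacked anti to the C8' benzyl group (8,8'-trans), the weakly coordinating potassium ion favours an open antiperiplanar transition state that gives the syn (erythro, 7S) carbinol, and in situ silylation of the aldolate blocks retro-aldol equilibration.

Step 9
Reactants: 18 the silylated aldol lactone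
Product: 20 (S)-(4-hydroxy-3,5-dimethoxyphenyl)[(3R,4R)-4-(4-hydroxy-3-methoxybenzyl)oxolan-3-yl]methanol (target), via tris-silyl tetrahydrofuran 19 (not isolated)
Conditions: Fe3(CO)12 (10 mol %), 1,1,3,3-tetramethyldisiloxane (TMDS, 4 equiv), toluene, 100 °C; then THF, TBAF/AcOH (1:1, 4 equiv), 0 °C to rt
Reagents that add atoms: none
Why: Iron-catalysed hydrosilylative ester-to-ether deoxygenation takes the lactone C=O through the silyl acetal to CH2 without a Lewis acid, so the benzylic C7–O bond and all three stereocentres are untouched, and acetic acid-buffered fluoride desilylation then frees the three hydroxyl groups without quinone methide formation.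

## Compound list

1 | catechol (benzene-1,2-diol) | Oc1ccccc1O | starting material
2 | guaiacol (2-methoxyphenol) | COc1ccccc1O | intermediate
3 | 4-bromo-2-methoxyphenol | COc1cc(Br)ccc1O | intermediate
4 | (4-bromo-2-methoxyphenoxy)triisopropylsilane | COc1cc(Br)ccc1O[Si](C(C)C)(C(C)C)C(C)C | intermediate
5 | 3-methyleneoxetane | C=C1COC1 | starting material
6 | 9-(oxetan-3-ylmethyl)-9-borabicyclo[3.3.1]nonane | O1CC(CB2C3CCCC2CCC3)C1 | intermediate
7 | 3-[3-methoxy-4-(triisopropylsilyloxy)benzyl]oxetane | COc1cc(CC2COC2)ccc1O[Si](C(C)C)(C(C)C)C(C)C | intermediate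
8 | carbon monoxide | [C-]#[O+] | starting material
9 | (4R)-4-[3-methoxy-4-(triisopropylsilyloxy)benzyl]oxolan-2-one | COc1cc(C[C@H]2COC(=O)C2)ccc1O[Si](C(C)C)(C(C)C)C(C)C | intermediate
10 | p-cresol (4-methylphenol) | Cc1ccc(O)cc1 | starting material
11 | 2,6-dibromo-4-methylphenol | Cc1cc(Br)c(O)c(Br)c1 | intermediate
12 | 2,6-dibromo-4-(dibromomethyl)phenol | BrC(Br)c1cc(Br)c(O)c(Br)c1 | intermediate
13 | 3,5-dibromo-4-hydroxybenzaldehyde | O=Cc1cc(Br)c(O)c(Br)c1 | intermediate
14 | syringaldehyde (4-hydroxy-3,5-dimethoxybenzaldehyde) | COc1cc(C=O)cc(OC)c1O | intermediate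
15 | 4-(tert-butyldimethylsilyloxy)-3,5-dimethoxybenzaldehyde | COc1cc(C=O)cc(OC)c1O[Si](C)(C)C(C)(C)C | intermediate
16 | potassium (4R)-4-[3-methoxy-4-(triisopropylsilyloxy)benzyl]-4,5-dihydrofuran-2-olate | COc1cc(C[C@H]2COC([O-])=C2)ccc1O[Si](C(C)C)(C(C)C)C(C)C.[K+] | intermediate
17 | potassium (S)-alkoxide of the syn, 3,4-trans aldol adduct, (3S,4R) lactone | COc1cc(C[C@H]2COC(=O)[C@@H]2[C@H]([O-])c2cc(OC)c(O[Si](C)(C)C(C)(C)C)c(OC)c2)ccc1O[Si](C(C)C)(C(C)C)C(C)C.[K+] | intermediate
18 | (3S,4R)-3-{(S)-[4-(tert-butyldimethylsilyloxy)-3,5-dimethoxyphenyl](triethylsilyloxy)methyl}-4-[3-methoxy-4-(triisopropylsilyloxy)benzyl]oxolan-2-one | COc1cc(C[C@H]2COC(=O)[C@@H]2[C@H](O[Si](CC)(CC)CC)c2cc(OC)c(O[Si](C)(C)C(C)(C)C)c(OC)c2)ccc1O[Si](C(C)C)(C(C)C)C(C)C | intermediate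
19 | (3R,4R)-3-{(S)-[4-(tert-butyldimethylsilyloxy)-3,5-dimethoxyphenyl](triethylsilyloxy)methyl}-4-[3-methoxy-4-(triisopropylsilyloxy)benzyl]oxolane | COc1cc(C[C@H]2COC[C@@H]2[C@H](O[Si](CC)(CC)CC)c2cc(OC)c(O[Si](C)(C)C(C)(C)C)c(OC)c2)ccc1O[Si](C(C)C)(C(C)C)C(C)C | intermediate
20 | (S)-(4-hydroxy-3,5-dimethoxyphenyl)[(3R,4R)-4-(4-hydroxy-3-methoxybenzyl)oxolan-3-yl]methanol | COc1cc(C[C@H]2COC[C@@H]2[C@H](O)c2cc(OC)c(O)c(OC)c2)ccc1O | target

## Step count and risks

Total step count: 9.
Longest linear sequence: 6 (steps 1, 2, 3, 4, 8, 9).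

**Step 4 (the new step).** Oxetanes carbonylate more slowly than epoxides. Cationic oligomerisation may compete, and the enantiotopic C–O discrimination may be only moderate. The fallback uses known chemistry, sets out from 4 and returns at 9.
- Suzuki allylation of 4 with allylboronic acid pinacol ester (Pd(PPh3)4, K3PO4, dioxane–water) gives (4-allyl-2-methoxyphenoxy)triisopropylsilane F1.
- Cycloaddition of F1 with dichloroketene F2, generated in the flask from trichloroacetyl chloride and Zn–Cu couple in ether, gives racemic 2,2-dichloro-3-[3-methoxy-4-(triisopropylsilyloxy)benzyl]cyclobutan-1-one F3.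
- Zn dust in AcOH removes both chlorines to give prochiral 3-[3-methoxy-4-(triisopropylsilyloxy)benzyl]cyclobutan-1-one F4.
- The established catalytic asymmetric Baeyer–Villiger desymmetrisation of 3-substituted cyclobutanones (Sc(OTf)3 with a chiral N,N'-dioxide ligand and mCPBA, EtOAc, −20 °C) expands F4 to lactone 9.

**Step 8.** The syn/anti ratio at C7 may erode through retro-aldol before silylation, or the potassium enolate may self-condense. The fallback sets out from 9 (with 15) and returns at 18. It sets C7 by ketone reduction instead of by the aldol step.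
- An unselective aldol addition with LiN(iPr)2 (LDA) gives the free 3,4-trans aldol adduct as a mixture of C7 epimers F5.
- Dess–Martin oxidation converges both epimers on (3S,4R)-3-[4-(tert-butyldimethylsilyloxy)-3,5-dimethoxybenzoyl]-4-[3-methoxy-4-(triisopropylsilyloxy)benzyl]oxolan-2-one F6.
- Chelation-controlled reduction with Zn(BH4)2 (ether, −78 to 0 °C) delivers hydride to the chelated ketone from the side of the C8 hydrogen and gives the syn (7S) hydroxy lactone F7.
- TESCl/imidazole converts F7 into 18.

**Step 9.** The hindered α-branched lactone may stop at the silyl lactol stage or be over-reduced to the diol. The fallback sets out from 18 and returns at 19. It rebuilds the ether ring from an open diol instead of deoxygenating the carbonyl group.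
- LiBH4 (THF, 0 °C) opens 18 to (2R,3R)-2-{(S)-[4-(tert-butyldimethylsilyloxy)-3,5-dimethoxyphenyl](triethylsilyloxy)methyl}-3-[3-methoxy-4-(triisopropylsilyloxy)benzyl]butane-1,4-diol F8.
- Mitsunobu cyclodehydration of this 1,4-diol (PPh3, DIAD, THF) closes the tetrahydrofuran. The protected C7 oxygen cannot compete, so 19 results.
- 19 is then desilylated with TBAF/AcOH as in step 9.

## Further compounds

F1 | step 4 | (4-allyl-2-methoxyphenoxy)triisopropylsilane | C=CCc1ccc(O[Si](C(C)C)(C(C)C)C(C)C)c(OC)c1
F2 | step 4 | dichloroketene | ClC(Cl)=C=O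
F3 | step 4 | racemic 2,2-dichloro-3-[3-methoxy-4-(triisopropylsilyloxy)benzyl]cyclobutan-1-one | COc1cc(CC2CC(=O)C2(Cl)Cl)ccc1O[Si](C(C)C)(C(C)C)C(C)C
F4 | step 4 | 3-[3-methoxy-4-(triisopropylsilyloxy)benzyl]cyclobutan-1-one | COc1cc(CC2CC(=O)C2)ccc1O[Si](C(C)C)(C(C)C)C(C)C
F5 | step 8 | (3S,4R)-3-{[4-(tert-butyldimethylsilyloxy)-3,5-dimethoxyphenyl](hydroxy)methyl}-4-[3-methoxy-4-(triisopropylsilyloxy)benzyl]oxolan-2-one, mixture of C7 epimers | COc1cc(C[C@H]2COC(=O)[C@@H]2C(O)c2cc(OC)c(O[Si](C)(C)C(C)(C)C)c(OC)c2)ccc1O[Si](C(C)C)(C(C)C)C(C)C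
F6 | step 8 | (3S,4R)-3-[4-(tert-butyldimethylsilyloxy)-3,5-dimethoxybenzoyl]-4-[3-methoxy-4-(triisopropylsilyloxy)benzyl]oxolan-2-one | COc1cc(C[C@H]2COC(=O)[C@@H]2C(=O)c2cc(OC)c(O[Si](C)(C)C(C)(C)C)c(OC)c2)ccc1O[Si](C(C)C)(C(C)C)C(C)C
F7 | step 8 | (3S,4R)-3-{(S)-[4-(tert-butyldimethylsilyloxy)-3,5-dimethoxyphenyl](hydroxy)methyl}-4-[3-methoxy-4-(triisopropylsilyloxy)benzyl]oxolan-2-one | COc1cc(C[C@H]2COC(=O)[C@@H]2[C@H](O)c2cc(OC)c(O[Si](C)(C)C(C)(C)C)c(OC)c2)ccc1O[Si](C(C)C)(C(C)C)C(C)C
F8 | step 9 | (2R,3R)-2-{(S)-[4-(tert-butyldimethylsilyloxy)-3,5-dimethoxyphenyl](triethylsilyloxy)methyl}-3-[3-methoxy-4-(triisopropylsilyloxy)benzyl]butane-1,4-diol | COc1cc(C[C@@H](CO)[C@H](CO)[C@H](O[Si](CC)(CC)CC)c2cc(OC)c(O[Si](C)(C)C(C)(C)C)c(OC)c2)ccc1O[Si](C(C)C)(C(C)C)C(C)C
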